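**Plan**
1. Retrosynthesis: C3–H is traced back to a C3–CO2allyl helper and the 7-OH to its allyl ether, both of which leave in one palladium step. Ring C is then cut at O1–C8a and at C3–C4, giving 4-(allyloxy)-2-fluorobenzoyl chloride (ring A with C4) and an O-silylated α-aryl-β-hydroxy allyl ester (O1–C2–C3 carrying the ring B chromene).
2. Enabling feature: in ring C the ketone carbon C4 sits on C4a, directly ortho to the O1-bearing C8a, and C3 lies between C4 and the O1–C2H2 unit. An O1–C2–C3 piece nucleophilic at both ends (enolate carbon, alkoxide oxygen) therefore matches a 2-fluoroaroyl piece electrophilic at C4 and, once C4=O exists, at C8a.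
3. Forward order: the dimethylpyran ring of the chromene is made first (phenol + enal, oxa-6π closure), then the arylacetate chain, its hydroxymethyl arm and the silyl mask. Ring C is closed last, onto ring A, by C-acylation and SNAr in one pot.
4. Stereochemistry: C3, the only stereocentre, stays racemic and quaternary until the last step, where palladium-catalysed decarboxylative protonation under a PHOX ligand sets it as S. No step follows that could epimerise it.

Key step: step 8

Assumption: with Meldrum's acid as proton donor one enantiomer of the t-BuPHOX ligand is taken to give the (S)-ketone; the sense of induction is assigned by a test reaction.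

**Step 1**
Reactants: 1 4-bromo-3-methoxyphenol; 2 3-methylbut-2-enal
Product: 3 6-bromo-7-methoxy-2,2-dimethyl-2H-chromene
Conditions: PhB(OH)2 (1 equiv, recovered unchanged), AcOH, toluene, reflux, Dean–Stark
Reagents that add atoms: none
Why: Phenylboronic acid templates an ortho-selective condensation of the phenol with the enal to a benzodioxaborin that fragments on heating to an ortho-quinone methide, whose oxa-6π electrocyclisation gives the 2H-chromene; of the two ortho positions only the unhindered one para to OMe should react, so Br ends at C6 and OMe at C7.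

**Step 2**
Reactants: 3 6-bromo-7-methoxy-2,2-dimethyl-2H-chromene
Product: 4 ethyl 2-(7-methoxy-2,2-dimethyl-2H-chromen-6-yl)acetate
Conditions: BrZnCH2CO2Et (1.5 equiv), Pd2(dba)3 (2.5 mol %), XPhos (10 mol %), THF, 65 °C
Reagents that add atoms: (2-ethoxy-2-oxoethyl)zinc bromide, CCOC(=O)C[Zn]Br
Why: Negishi-type coupling of the aryl bromide with the Reformatsky zinc enolate (palladium-catalysed ester α-arylation) needs no added base and tolerates the chromene alkene and the ortho-methoxy group.

**Step 3**
Reactants: 4 ethyl 2-(7-methoxy-2,2-dimethyl-2H-chromen-6-yl)acetate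
Product: 5 allyl 2-(7-methoxy-2,2-dimethyl-2H-chromen-6-yl)acetate
Conditions: Ti(OEt)4 (0.2 equiv), allyl alcohol (solvent), 95 °C, EtOH distilled off
Reagents that add atoms: prop-2-en-1-ol, C=CCO
Why: Titanate-catalysed transesterification in excess allyl alcohol is near-neutral and spares the acid-sensitive chromene; the allyl ester is brought in only after the palladium-catalysed coupling so that it cannot be ionised there.

**Step 4**
Reactants: 5 allyl 2-(7-methoxy-2,2-dimethyl-2H-chromen-6-yl)acetate
Product: 6 allyl 3-hydroxy-2-(7-methoxy-2,2-dimethyl-2H-chromen-6-yl)propanoate (racemic)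
Conditions: LiN(SiMe3)2 (1.1 equiv), THF, −78 °C; monomeric CH2O (from cracked paraformaldehyde, 3 equiv), −78 °C; AcOH quench at −78 °C
Reagents that add atoms: formaldehyde, C=O
Why: Aldol addition of the lithium ester enolate to monomeric formaldehyde at −78 °C should give the β-hydroxy ester, and the cold acidic quench forestalls E1cB dehydration; the new centre is racemic and is overwritten later.

**Step 5**
Reactants: 6 allyl 3-hydroxy-2-(7-methoxy-2,2-dimethyl-2H-chromen-6-yl)propanoate
Product: 7 allyl 3-[(tert-butyldimethylsilyl)oxy]-2-(7-methoxy-2,2-dimethyl-2H-chromen-6-yl)propanoate (racemic)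
Conditions: TBSCl (1.2 equiv), imidazole (2 equiv), CH2Cl2, 0 → 20 °C
Reagents that add atoms: tert-butyldimethylsilyl chloride, CC(C)(C)[Si](C)(C)Cl
Why: Standard imidazole-promoted silylation of the primary alcohol masks the future O1, so that in step 8 the enolate is acylated at carbon without O-acylation or β-elimination and fluoride can release the alkoxide on demand.

**Step 6**
Reactants: 8 2-fluoro-4-hydroxybenzoic acid
Product: 10 4-(allyloxy)-2-fluorobenzoic acid, via allyl 4-(allyloxy)-2-fluorobenzoate 9 (not isolated)
Conditions: allyl bromide (2.3 equiv), K2CO3 (2.5 equiv), DMF, 40 °C; then NaOH (2 M aq), MeOH, 20 °C; 1 M HCl to pH 2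
Reagents that add atoms: allyl bromide, C=CCBr; sodium hydroxide, [Na+].[OH-]
Why: Williamson allylation of both acidic oxygens followed by saponification of the ester leaves the aryl allyl ether, which is inert to acid chloride formation, amide base and fluoride and is removable by the same palladium chemistry that later excises the C3 carboxyl.

**Step 7**
Reactants: 10 4-(allyloxy)-2-fluorobenzoic acid
Product: 11 4-(allyloxy)-2-fluorobenzoyl chloride
Conditions: (COCl)2 (1.3 equiv), DMF (cat.), CH2Cl2, 0 → 20 °C; volatiles removed, used crude
Reagents that add atoms: oxalyl chloride, O=C(Cl)C(Cl)=O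
Why: Vilsmeier-type activation by oxalyl chloride with catalytic DMF converts the acid into the acid chloride, the aryl fluoride and the allyl ether being inert.

**Step 8**
Reactants: 7 allyl 3-[(tert-butyldimethylsilyl)oxy]-2-(7-methoxy-2,2-dimethyl-2H-chromen-6-yl)propanoate; 11 4-(allyloxy)-2-fluorobenzoyl chloride
Product: 14 allyl 7-(allyloxy)-3-(7-methoxy-2,2-dimethyl-2H-chromen-6-yl)-4-oxochromane-3-carboxylate (racemic), via silyl keto ester 12 (not isolated), via hydroxy keto ester 13 (not isolated)
Conditions: LiN(SiMe3)2 (1.15 equiv), THF, −78 °C; 11 (1.1 equiv), −78 → 0 °C; then Bu4NF (2.5 equiv), 0 → 40 °C, one pot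
Reagents that add atoms: none
Why: The tetrasubstituted lithium ester enolate of 7 is C-acylated by 11 (Claisen-type acylation), which forms C3–C4 and gives the ortho-fluoroaryl ketone 12; fluoride then removes the silyl group and the C2 alkoxide of 13 attacks C8a ipso to fluorine by addition–elimination through a Meisenheimer complex stabilised by the new ortho C4=O, which forms O1–C8a. The closest known reaction types are the tandem C-acylation/intramolecular SNAr annulation of 2-halobenzoyl chlorides used for chromones and 4-quinolones, and the aldol/SNAr route to chroman-4-ones. Ring C closes in 6-exo-trig fashion at the arene carbon C8a. C3 becomes quaternary and racemic; no control is sought because the carboxyl is excised in step 9, where C3 is set. The step needs C- over O-acylation, which the lithium enolate in THF with an acid chloride at low temperature should favour, and ring closure over retro-aldol loss of formaldehyde or C3–C4 cleavage. Closure is secured because quaternary C3 has no hydrogen for dehydration, the C8a fluorine is the only leaving group ortho to C4=O, the geminal substitution at C3 favours cyclisation, and retro-aldol is reversible whereas the SNAr is not.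

**Step 9**
Reactants: 14 allyl 7-(allyloxy)-3-(7-methoxy-2,2-dimethyl-2H-chromen-6-yl)-4-oxochromane-3-carboxylate
Product: 16 (3S)-7-hydroxy-3-(7-methoxy-2,2-dimethyl-2H-chromen-6-yl)chroman-4-one, via (3S)-7-allyloxy isoflavanone 15 (not isolated)
Conditions: Pd2(dba)3 (5 mol %), t-BuPHOX [4-tert-butyl-2-(2-diphenylphosphanylphenyl)-4,5-dihydrooxazole] (12.5 mol %; the enantiomer that gives the 3S ketone), Meldrum's acid (4 equiv), 1,4-dioxane, 40 °C
Reagents that add atoms: none
Why: Zerovalent palladium ionises the allyl ester (Tsuji–Trost-type oxidative addition), CO2 is lost, and the enolate held by the PHOX-ligated allylpalladium cation is protonated by Meldrum's acid on one face to set C3 as S (decarboxylative asymmetric protonation, a reaction type established for 3-aryl-chroman-4-one allyl esters, where the ortho-methoxy group on the aryl is expected to help); the same catalyst then ionises the aryl allyl ether and the Meldrum's acid anion scavenges both allyl groups, so the phenol is freed under mildly acidic conditions that leave C3 untouched.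

**Compound list**
1 | 4-bromo-3-methoxyphenol | COc1cc(O)ccc1Br | starting material
2 | 3-methylbut-2-enal | CC(C)=CC=O | starting material
3 | 6-bromo-7-methoxy-2,2-dimethyl-2H-chromene | COc1cc2OC(C)(C)C=Cc2cc1Br | intermediate
4 | ethyl 2-(7-methoxy-2,2-dimethyl-2H-chromen-6-yl)acetate | CCOC(=O)Cc1cc2C=CC(C)(C)Oc2cc1OC | intermediate
5 | allyl 2-(7-methoxy-2,2-dimethyl-2H-chromen-6-yl)acetate | C=CCOC(=O)Cc1cc2C=CC(C)(C)Oc2cc1OC | intermediate
6 | allyl 3-hydroxy-2-(7-methoxy-2,2-dimethyl-2H-chromen-6-yl)propanoate, racemic | C=CCOC(=O)C(CO)c1cc2C=CC(C)(C)Oc2cc1OC | intermediate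
7 | allyl 3-[(tert-butyldimethylsilyl)oxy]-2-(7-methoxy-2,2-dimethyl-2H-chromen-6-yl)propanoate, racemic | C=CCOC(=O)C(CO[Si](C)(C)C(C)(C)C)c1cc2C=CC(C)(C)Oc2cc1OC | intermediate
8 | 2-fluoro-4-hydroxybenzoic acid | OC(=O)c1ccc(O)cc1F | starting material
9 | allyl 4-(allyloxy)-2-fluorobenzoate (not isolated) | C=CCOC(=O)c1ccc(OCC=C)cc1F | intermediate
10 | 4-(allyloxy)-2-fluorobenzoic acid | C=CCOc1ccc(C(=O)O)c(F)c1 | intermediate
11 | 4-(allyloxy)-2-fluorobenzoyl chloride | C=CCOc1ccc(C(=O)Cl)c(F)c1 | intermediate
12 | allyl 2-[4-(allyloxy)-2-fluorobenzoyl]-3-[(tert-butyldimethylsilyl)oxy]-2-(7-methoxy-2,2-dimethyl-2H-chromen-6-yl)propanoate, racemic (silyl keto ester, not isolated) | C=CCOC(=O)C(CO[Si](C)(C)C(C)(C)C)(c1cc2C=CC(C)(C)Oc2cc1OC)C(=O)c1ccc(OCC=C)cc1F | intermediate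
13 | allyl 2-[4-(allyloxy)-2-fluorobenzoyl]-3-hydroxy-2-(7-methoxy-2,2-dimethyl-2H-chromen-6-yl)propanoate, racemic, present as its alkoxide (hydroxy keto ester, not isolated) | C=CCOC(=O)C(CO)(c1cc2C=CC(C)(C)Oc2cc1OC)C(=O)c1ccc(OCC=C)cc1F | intermediate
14 | allyl 7-(allyloxy)-3-(7-methoxy-2,2-dimethyl-2H-chromen-6-yl)-4-oxochromane-3-carboxylate, racemic | C=CCOC(=O)C1(c2cc3C=CC(C)(C)Oc3cc2OC)COc2cc(OCC=C)ccc2C1=O | intermediate
15 | (3S)-7-(allyloxy)-3-(7-methoxy-2,2-dimethyl-2H-chromen-6-yl)chroman-4-one (not isolated) | COc1cc2c(cc1[C@H]1COc3cc(OCC=C)ccc3C1=O)C=CC(C)(C)O2 | intermediate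
16 | (3S)-7-hydroxy-3-(7-methoxy-2,2-dimethyl-2H-chromen-6-yl)chroman-4-one | COc1cc2c(cc1[C@H]1COc3cc(O)ccc3C1=O)C=CC(C)(C)O2 | target

Total step count: 9. Longest linear sequence: 7 steps (steps 1, 2, 3, 4, 5, 8, 9).

**Steps most likely to fail**

Step 8. The hindered enolate may be acylated at oxygen instead of carbon. After desilylation the alkoxide may lose formaldehyde by retro-aldol faster than it closes, or the non-enolisable β-keto ester may be cleaved at C3–C4 by adventitious hydroxide. The fallback sets out from 5 and 11 and comes back at 14; it attaches the ring A acyl group before the C2 carbon. Compound 5 is deprotonated with LiN(SiMe3)2 (2.1 equiv, THF, −78 °C) and acylated with 11 to give allyl 3-[4-(allyloxy)-2-fluorophenyl]-2-(7-methoxy-2,2-dimethyl-2H-chromen-6-yl)-3-oxopropanoate F1. F1 is then stirred with paraformaldehyde and K2CO3 in MeCN at 20–45 °C. Hydroxymethylation at C3 under excess formaldehyde keeps regenerating the alkoxide of 13, and the SNAr closure should deliver 14 (tandem aldol/SNAr).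

Step 9. Facial selectivity in the protonation may be insufficient, the enolate may be allylated at carbon instead of protonated, or the aryl allyl ether may ionise too slowly. The fallback sets out from 14 and comes back at 16; it replaces asymmetric catalysis by resolution. Pd(PPh3)4 (5 mol %) with HCO2H/Et3N in THF at 20 °C removes both allyl groups without stereocontrol and gives racemic 7-hydroxy-3-(7-methoxy-2,2-dimethyl-2H-chromen-6-yl)chroman-4-one F2. The enantiomers of F2 are separated by preparative supercritical-fluid chromatography on a chiral stationary phase to give 16; the unwanted enantiomer is racemised with Et3N and recycled.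

Step 4. The aldolate may dehydrate by E1cB to the 2-arylacrylate, or formaldehyde may oligomerise before it is captured. The fallback sets out from 5 and comes back at 6; it replaces the aldol by formylation and reduction. Crossed Claisen condensation of 5 with allyl formate and NaH (THF, 0 → 20 °C) gives allyl 3-hydroxy-2-(7-methoxy-2,2-dimethyl-2H-chromen-6-yl)prop-2-enoate F3, the enol form of the α-formyl ester. NaBH4 in MeOH at 0 °C then reduces F3 to 6.

**Further compounds**
F1 | step 8 | allyl 3-[4-(allyloxy)-2-fluorophenyl]-2-(7-methoxy-2,2-dimethyl-2H-chromen-6-yl)-3-oxopropanoate | C=CCOC(=O)C(c1cc2C=CC(C)(C)Oc2cc1OC)C(=O)c1ccc(OCC=C)cc1F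
F2 | step 9 | racemic 7-hydroxy-3-(7-methoxy-2,2-dimethyl-2H-chromen-6-yl)chroman-4-one | COc1cc2c(cc1C1COc3cc(O)ccc3C1=O)C=CC(C)(C)O2
F3 | step 4 | allyl 3-hydroxy-2-(7-methoxy-2,2-dimethyl-2H-chromen-6-yl)prop-2-enoate | C=CCOC(=O)C(=CO)c1cc2C=CC(C)(C)Oc2cc1OC
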